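All constants are assumed, and the outcome is calculated.

5 questions stand on 4 flasks, and I reckon them with one number.

| setting | oak | elm | ash | alder |
|---|---|---|---|---|
| starting material | 20 mM (in portions, 2, over 1.0 min) | 20 mM | 20 mM | 20 mM (fed, over 1.0 min) |
| partner | 60.0 mM | 60.0 mM | 60.0 mM (fed, over 1.0 min) | 60.0 mM |
| free catalyst | 1.8 mM | 1.8 mM | 1.8 mM | 1.8 mM |
| time | 2.5 min | 2.5 min | 2.5 min | 2.5 min |
| remark | first portion at the start, last at 1.0 min | everything together at the start | all else is in the flask from the start; the feed brings no volume worth counting | all else is in the flask from the start; the feed brings no volume worth counting |

    starting material + free catalyst → free catalyst + open intermediate (k1 = 45.8 M⁻¹ s⁻¹)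
    free catalyst + open intermediate ⇌ catalyst intermediate (K2 = 107 M⁻¹, k2 = 296 M⁻¹ s⁻¹)
    partner + catalyst intermediate → free catalyst + target (k3 = 5.01 M⁻¹ s⁻¹)
    starting material + partner → uncatalysed product (k4 = 0.0377 M⁻¹ s⁻¹)
    free catalyst → spent catalyst (k5 = 0.0773 s⁻¹)
    free catalyst + target ⇌ idle complex (K6 = 18 M⁻¹, k6 = 3.02 M⁻¹ s⁻¹)

- the flask that comes out highest in amount of uncatalysed product, in percent of the starting material charged; "all alike" if 1.5 percentage points covers them all (oak / elm / ash / alder / all alike)
- amount of uncatalysed product at the end, in percent of the starting material charged, oak
- amount of uncatalysed product at the end, in percent of the starting material charged, elm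
- amount of uncatalysed product at the end, in percent of the starting material charged, ash
- amount of uncatalysed product at the end, in percent of the starting material charged, alder

- for target the idle complex is counted in
- run time (oak): 2.5 min

I start with elm in its first instants. Step 1 removes starting material at 0.0824 s⁻¹, faster than step 4, a pseudo-first-order loss at 0.00226 s⁻¹ with partner at its charge. But free catalyst dies at 0.0773 s⁻¹, a lifetime of 12.9 s.

So I multiply k1 by the catalyst charge and by that lifetime, which gives 1.07. I name this the catalyst dose, the logarithmic loss of starting material that one charge of catalyst can deal in its whole life. Binding moves the dose later but does not shrink it, since step 5 is the one exit from the catalyst's forms. With partner at its charge, the step from catalyst intermediate back to free catalyst and open intermediate runs at 2.77 s⁻¹, faster than step 3 at 0.301 s⁻¹.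

Material present from the start therefore keeps 34.4% of itself against step 1. Towards the end of elm step 4 carries on, with a half-life of 5.1 min by that step alone.

Uncatalysed product is then the pseudo-first-order constant of step 4 times time times the mean share of starting material, so I replace each curve by its mean. Holding [partner] at its charge makes these figures lean high.

For elm, I take the mean of the surviving share at its start and at the end of the run, add the early excess over one lifetime, and get 11.9%. In oak, I reckon the first portion, half the charge, like elm. If free catalyst decays without binding, 0.968% of the dose is left at 1.0 min, so I count the second portion of oak as untouched, which gives 15.2%.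

In ash, partner climbs linearly, so I take its mean over the feed as 0.5 of its charge, giving 8.70%. In alder, starting material climbs instead, and by the same decay I give fed material a mean dose of 0.228. That keeps 79.6% and gives 20.1%, so alder stands highest in my reckoning.

The forecast also names alder, with 14.1% for oak, 11.6% for elm, 8.4% for ash and 18.3% for alder, each lower than mine , on the ground that “fed starting material mostly misses the catalyst”.

The simulation gives 14.1% for oak, 11.3% for elm, 8.59% for ash and 18.6% for alder, so alder is highest. Elm ends with 25.2% starting material and 11.3% uncatalysed product, together 36.5% against the 34.4% that the dose lets past step 1. The neighbour of ash charged with 0.45 mM free catalyst has a dose of 0.267, which lets 76.6% past, and it ends with 58.9% starting material and 17.9% uncatalysed product, together 76.8%.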